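**Retrosynthetic overview**
1. The target, (3R,3'R,6'R)-siphonaxanthin, is cut at C11=C12 and C11'=C12' (two Wittig reactions) into an ε-end C15 phosphonium salt, the C10 trienedial and a β-end C15 keto phosphonium salt that already carries the C8 ketone and the C19 oxygen.
2. β half: the β ring is bought as the (4R,6R)-hydroxy ketone; C6–C7 comes from a Negishi coupling of its enol triflate with a zinc amide enolate, and C8–C9 from acylation of a vinyllithium made from but-2-yne-1,4-diol by syn-hydrostannation (this fixes 9E and the C19 oxygen).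
3. ε half: the C15 salt comes from (3R,6R)-3-hydroxy-α-ionone, this from its C3' epimer by Mitsunobu inversion, and the epimer from a bridged lactone (2-oxabicyclo[2.2.2]oct-5-en-3-one) by half-reduction and Wittig opening.
4. Key disconnection: the C5'–C6' bond of the ε ring, made by Pd-catalysed bridging α-alkenylation of a δ-lactone enolate. The enabling feature is that O3' and C7' sit on C3' and C6', which are 1,4 across the ε ring; tying O3' to C7' at the carboxyl level gives a six-membered lactone (O, C7', C6', C1', C2', C3') whose α-carbon is C6' and which carries C4'=C5'(CH3) as a (Z)-iodoalkenyl arm on C3'.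
5. Ring order: temporary lactone ring (step 4), then the ε carbocycle closed across it (step 5), then the lactone ring removed (steps 6 and 7); the β ring is never opened.

Key step: step 5

Remark: carotenoid numbering is used for atoms; the hydroxy ketone of step 13 and the C10 dialdehyde of step 12 are taken as purchasable carotenoid intermediates, and Z isomers formed at new chain double bonds are assumed to equilibrate to the E forms, as is usual for carotenoids.

**Route**

Step 1
Reactants: 1 3,3-dimethylglutaric anhydride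
Product: 2 5-methoxy-3,3-dimethyl-5-oxopentanoic acid
Conditions: MeOH, reflux; evaporate
Reagents that add atoms: methanol (CO)
Why: Alcoholysis of a symmetric cyclic anhydride gives the half ester with no selectivity issue, so that one carboxyl (future C7') is masked and the other (future C3') stays free for activation.

Step 2
Reactants: 2 5-methoxy-3,3-dimethyl-5-oxopentanoic acid; 3 propyne
Product: 5 methyl 3,3-dimethyl-5-oxooct-6-ynoate, via acid chloride 4 (not isolated)
Conditions: (COCl)2, DMF (cat.), CH2Cl2, 0 °C → rt, evaporate; then propyne, PdCl2(PPh3)2 (2 mol %), CuI (4 mol %), Et3N, THF, rt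
Reagents that add atoms: none
Why: Acyl Sonogashira coupling of an acid chloride with a terminal alkyne gives the ynone (C3'–C4' bond) under conditions to which the methyl ester is inert.

Step 3
Reactants: 5 methyl 3,3-dimethyl-5-oxooct-6-ynoate
Product: 6 methyl (6Z)-7-iodo-3,3-dimethyl-5-oxooct-6-enoate
Conditions: NaI, AcOH, rt
Reagents that add atoms: sodium iodide ([Na+].[I-])
Why: Conjugate hydroiodination of an ynone is an anti addition that places iodine on the β-carbon cis to the acyl group, which fixes the (Z)-iodoalkene needed for C4'=C5'.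

Step 4
Reactants: 6 methyl (6Z)-7-iodo-3,3-dimethyl-5-oxooct-6-enoate
Product: 8 (6S)-6-[(1Z)-2-iodoprop-1-en-1-yl]-4,4-dimethyloxan-2-one, via hydroxy ester 7 (not isolated)
Conditions: (R)-2-methyl-CBS-oxazaborolidine (20 mol %), BH3·SMe2, THF, −30 °C; MeOH quench; then p-TsOH (cat.), toluene, 40 °C
Reagents that add atoms: none
Why: Corey–Bakshi–Shibata reduction with the iodoalkenyl group as the large substituent should set the (S) carbinol (C3'), and the δ-hydroxy ester then lactonises under acid catalysis, helped by the gem-dimethyl group.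

Step 5
Reactants: 8 (6S)-6-[(1Z)-2-iodoprop-1-en-1-yl]-4,4-dimethyloxan-2-one
Product: 11 (1S,4R)-5,8,8-trimethyl-2-oxabicyclo[2.2.2]oct-5-en-3-one, via lithium enolate 9 (not isolated), via chlorozinc enolate 10 (not isolated)
Conditions: LiN(SiMe3)2 (1.1 equiv), THF, −78 °C; ZnCl2 (1.2 equiv), −78 → 0 °C; then Pd2(dba)3 (2.5 mol %), P(t-Bu)3 (6 mol %), THF, 0 → 25 °C
Reagents that add atoms: none
Why: Zerovalent palladium inserts into the C–I bond of the (Z)-iodoalkene (C5'), the chlorozinc enolate transfers its α-carbon (C6') to palladium, and reductive elimination forms the C5'–C6' bond; the closest known reaction type is the Pd-catalysed intramolecular α-alkenylation of ketone, ester and amide enolates with alkenyl halides (a Negishi-type enolate coupling), which is established for bridged ring closures. The six-membered carbocycle (C1', C2', C3', C4', C5', C6', the future ε ring) is closed by bridging positions 3 and 6 of the oxanone across a boat, through a seven-membered palladacycle, with the enolate double bond exocyclic to the new ring (enolexo) and C4'=C5' endocyclic. The new stereocentre C6' is controlled entirely by C3' through the lactone tether, because the alkenyl arm can reach the planar enolate carbon only on its own face, so that only the cis-bridged (1S,4R) bicycle can form. The step needs C-alkenylation to be faster than Claisen self-condensation, dehydroiodination, [3,3] ring contraction of the allylic lactone enolate and ionisation of the allylic C3'–O bond by zerovalent palladium; the mild zinc enolate, the low temperature, the fast oxidative addition of an alkenyl iodide to the P(t-Bu)3-ligated catalyst and the Z geometry that holds C5' over C6' should secure this. Because C6' becomes a bridgehead next to the carbonyl it can no longer enolise, so neither epimerisation nor migration of C4'=C5' into conjugation is possible under the basic conditions.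

Step 6
Reactants: 11 (1S,4R)-5,8,8-trimethyl-2-oxabicyclo[2.2.2]oct-5-en-3-one
Product: 12 (1S,4R)-5,8,8-trimethyl-2-oxabicyclo[2.2.2]oct-5-en-3-ol
Conditions: i-Bu2AlH (1.1 equiv), CH2Cl2, −78 °C; aq. KNaC4H4O6
Reagents that add atoms: none
Why: Half-reduction of a lactone with i-Bu2AlH at low temperature stops at the lactol, which keeps C6' locked in the bridged hemiacetal until the aldehyde is used.

Step 7
Reactants: 12 (1S,4R)-5,8,8-trimethyl-2-oxabicyclo[2.2.2]oct-5-en-3-ol; 13 1-(triphenyl-λ5-phosphanylidene)propan-2-one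
Product: 14 (3E)-4-[(1R,4S)-4-hydroxy-2,6,6-trimethylcyclohex-2-en-1-yl]but-3-en-2-one
Conditions: 13 (2 equiv), toluene, 80 °C
Reagents that add atoms: none
Why: Wittig olefination of the open hydroxy aldehyde form of the lactol with a stabilised, nearly neutral ylide should give the (E)-enone (C7'=C8') and remove the temporary ring without a base strong enough to epimerise C6'.

Step 8
Reactants: 14 (3E)-4-[(1R,4S)-4-hydroxy-2,6,6-trimethylcyclohex-2-en-1-yl]but-3-en-2-one
Product: 15 (1R,4R)-3,5,5-trimethyl-4-[(1E)-3-oxobut-1-en-1-yl]cyclohex-2-en-1-yl 4-nitrobenzoate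
Conditions: 4-nitrobenzoic acid, PPh3, DIAD (diisopropyl azodicarboxylate), THF, 0 °C → rt
Reagents that add atoms: 4-nitrobenzoic acid (O=C(O)c1ccc(cc1)[N+](=O)[O-])
Why: Mitsunobu esterification is an SN2 displacement with inversion at C3', the carboxylate entering on the face away from the C6' side chain, which turns the 3',6'-cis series into the required 3',6'-trans (3'R) configuration.

Step 9
Reactants: 15 (1R,4R)-3,5,5-trimethyl-4-[(1E)-3-oxobut-1-en-1-yl]cyclohex-2-en-1-yl 4-nitrobenzoate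
Product: 16 (3E)-4-[(1R,4R)-4-hydroxy-2,6,6-trimethylcyclohex-2-en-1-yl]but-3-en-2-one
Conditions: K2CO3 (cat.), MeOH, 0 °C → rt
Reagents that add atoms: none
Why: Mild transesterification with methanol removes the activated nitrobenzoate without touching the enone or its γ-stereocentre C6'.

Step 10
Reactants: 16 (3E)-4-[(1R,4R)-4-hydroxy-2,6,6-trimethylcyclohex-2-en-1-yl]but-3-en-2-one; 17 vinylmagnesium bromide
Product: 18 (1E)-1-[(1R,4R)-4-hydroxy-2,6,6-trimethylcyclohex-2-en-1-yl]-3-methylpenta-1,4-dien-3-ol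
Conditions: CH2=CHMgBr (3 equiv), THF, −20 → 0 °C; H2O
Reagents that add atoms: none
Why: Grignard 1,2-addition to the methyl ketone (after deprotonation of the free hydroxyl) gives the tertiary bis-allylic carbinol, whose new centre does not matter because it is ionised in the next step.

Step 11
Reactants: 18 (1E)-1-[(1R,4R)-4-hydroxy-2,6,6-trimethylcyclohex-2-en-1-yl]-3-methylpenta-1,4-dien-3-ol
Product: 19 [(2E,4E)-5-[(1R,4R)-4-hydroxy-2,6,6-trimethylcyclohex-2-en-1-yl]-3-methylpenta-2,4-dien-1-yl](triphenyl)phosphonium bromide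
Conditions: PPh3·HBr, MeOH, 0 °C → rt
Reagents that add atoms: triphenylphosphine hydrobromide ([Br-].c1ccc(cc1)[PH+](c1ccccc1)c1ccccc1)
Why: Acid should ionise only the tertiary doubly allylic carbinol and the phosphine should capture the pentadienyl cation at its primary end (SN1' allylic transposition, the standard way to C15 Wittig salts), leaving the secondary ring carbinol alone.

Step 12
Reactants: 19 [(2E,4E)-5-[(1R,4R)-4-hydroxy-2,6,6-trimethylcyclohex-2-en-1-yl]-3-methylpenta-2,4-dien-1-yl](triphenyl)phosphonium bromide; 20 (2E,4E,6E)-2,7-dimethylocta-2,4,6-trienedial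
Product: 22 (2E,4E,6E,8E,10E,12E)-13-[(1R,4R)-4-hydroxy-2,6,6-trimethylcyclohex-2-en-1-yl]-2,7,11-trimethyltrideca-2,4,6,8,10,12-hexaenal, via ylide 21 (not isolated)
Conditions: 20 (3 equiv), NaOMe (1.1 equiv), MeOH/CH2Cl2, −10 °C → rt; then I2 (cat.), CH2Cl2, rt, diffuse light
Reagents that add atoms: none
Why: Wittig olefination with the dialdehyde in excess should give the mono-olefination product (C11'=C12'), and iodine-catalysed equilibration should convert Z isomers into the all-E hexaenal.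

Step 13
Reactants: 23 (4R,6R)-4-hydroxy-2,2,6-trimethylcyclohexan-1-one
Product: 24 (4R,6R)-4-{[tert-butyl(dimethyl)silyl]oxy}-2,2,6-trimethylcyclohexan-1-one
Conditions: t-BuMe2SiCl, imidazole, DMF, rt
Reagents that add atoms: tert-butyl(chloro)dimethylsilane (CC(C)(C)[Si](C)(C)Cl)
Why: Standard silylation protects the C3 carbinol for the enolate and organometallic steps that follow.

Step 14
Reactants: 24 (4R,6R)-4-{[tert-butyl(dimethyl)silyl]oxy}-2,2,6-trimethylcyclohexan-1-one
Product: 26 (4R)-4-{[tert-butyl(dimethyl)silyl]oxy}-2,6,6-trimethylcyclohex-1-en-1-yl trifluoromethanesulfonate, via lithium enolate 25 (not isolated)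
Conditions: LiN(i-Pr)2, THF, −78 → 0 °C; then PhN(SO2CF3)2, 0 °C → rt
Reagents that add atoms: N-phenylbis(trifluoromethanesulfonimide) (O=S(=O)(N(c1ccccc1)S(=O)(=O)C(F)(F)F)C(F)(F)F)
Why: The ketone can enolise only towards the methyl-bearing carbon, so O-triflation of the enolate gives the tetrasubstituted enol triflate that carries the C5=C6 double bond.

Step 15
Reactants: 26 (4R)-4-{[tert-butyl(dimethyl)silyl]oxy}-2,6,6-trimethylcyclohex-1-en-1-yl trifluoromethanesulfonate; 27 2-bromo-N-methoxy-N-methylacetamide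
Product: 29 2-[(4R)-4-{[tert-butyl(dimethyl)silyl]oxy}-2,6,6-trimethylcyclohex-1-en-1-yl]-N-methoxy-N-methylacetamide, via zinc reagent 28 (not isolated)
Conditions: Zn dust (Me3SiCl-activated), THF, 40 °C; then 26, Pd2(dba)3 (2.5 mol %), XPhos (6 mol %), THF, 60 °C
Reagents that add atoms: none
Why: Negishi coupling of the Reformatsky-type zinc amide enolate with the enol triflate forms the C6–C7 bond and puts C8 directly at the Weinreb amide level, and the neutral zinc reagent should leave the β,γ-double bond in place.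

Step 16
Reactants: 30 but-2-yne-1,4-diol
Product: 31 (2E)-2-(tributylstannyl)but-2-ene-1,4-diol
Conditions: Bu3SnH, PdCl2(PPh3)2 (2 mol %), THF, 0 °C → rt
Reagents that add atoms: tributylstannane (CCCC[SnH](CCCC)CCCC)
Why: Pd-catalysed hydrostannation is a syn addition and has no regiochemical issue on this symmetric alkyne, so tin (the future C8 position) ends up trans to the CH2OH that becomes C11.

Step 17
Reactants: 31 (2E)-2-(tributylstannyl)but-2-ene-1,4-diol
Product: 32 (2E)-2-(tributylstannyl)-4-[(triethylsilyl)oxy]but-2-en-1-ol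
Conditions: Et3SiCl (1.0 equiv), imidazole, CH2Cl2, −40 °C
Reagents that add atoms: chlorotriethylsilane (CC[Si](CC)(CC)Cl)
Why: Silylation should occur at the hydroxyl remote from the bulky stannyl group (the C11 oxygen), because the other hydroxymethyl group is geminal to SnBu3.

Step 18
Reactants: 32 (2E)-2-(tributylstannyl)-4-[(triethylsilyl)oxy]but-2-en-1-ol
Product: 33 tert-butyl(dimethyl){[(2E)-2-(tributylstannyl)-4-[(triethylsilyl)oxy]but-2-en-1-yl]oxy}silane
Conditions: t-BuMe2SiCl, imidazole, DMF, rt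
Reagents that add atoms: tert-butyl(chloro)dimethylsilane (CC(C)(C)[Si](C)(C)Cl)
Why: Standard silylation gives the C19 oxygen a robust group that is orthogonal to the labile triethylsilyl ether.

Step 19
Reactants: 33 tert-butyl(dimethyl){[(2E)-2-(tributylstannyl)-4-[(triethylsilyl)oxy]but-2-en-1-yl]oxy}silane; 29 2-[(4R)-4-{[tert-butyl(dimethyl)silyl]oxy}-2,6,6-trimethylcyclohex-1-en-1-yl]-N-methoxy-N-methylacetamide
Product: 35 (3E)-3-({[tert-butyl(dimethyl)silyl]oxy}methyl)-1-[(4R)-4-{[tert-butyl(dimethyl)silyl]oxy}-2,6,6-trimethylcyclohex-1-en-1-yl]-5-[(triethylsilyl)oxy]pent-3-en-2-one, via vinyllithium 34 (not isolated)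
Conditions: n-BuLi (1.05 equiv), THF, −78 °C; then 29, −78 → −40 °C; H2O
Reagents that add atoms: none
Why: Tin–lithium exchange keeps the alkene geometry and the vinyllithium acylates the Weinreb amide once (stable chelated tetrahedral intermediate), which forms the C8–C9 bond and the enone with C8 trans to C11.

Step 20
Reactants: 35 (3E)-3-({[tert-butyl(dimethyl)silyl]oxy}methyl)-1-[(4R)-4-{[tert-butyl(dimethyl)silyl]oxy}-2,6,6-trimethylcyclohex-1-en-1-yl]-5-[(triethylsilyl)oxy]pent-3-en-2-one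
Product: 36 (3E)-3-({[tert-butyl(dimethyl)silyl]oxy}methyl)-1-[(4R)-4-{[tert-butyl(dimethyl)silyl]oxy}-2,6,6-trimethylcyclohex-1-en-1-yl]-5-hydroxypent-3-en-2-one
Conditions: pyridinium p-toluenesulfonate (cat.), MeOH/CH2Cl2, 0 °C
Reagents that add atoms: none
Why: Acid-catalysed methanolysis cleaves the primary triethylsilyl ether much faster than the two tert-butyldimethylsilyl ethers, which should free only the C11 hydroxyl.

Step 21
Reactants: 36 (3E)-3-({[tert-butyl(dimethyl)silyl]oxy}methyl)-1-[(4R)-4-{[tert-butyl(dimethyl)silyl]oxy}-2,6,6-trimethylcyclohex-1-en-1-yl]-5-hydroxypent-3-en-2-one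
Product: 38 [(2E)-3-({[tert-butyl(dimethyl)silyl]oxy}methyl)-5-[(4R)-4-{[tert-butyl(dimethyl)silyl]oxy}-2,6,6-trimethylcyclohex-1-en-1-yl]-4-oxopent-2-en-1-yl](triphenyl)phosphonium bromide, via allylic bromide 37 (not isolated)
Conditions: CBr4, PPh3, CH2Cl2, 0 °C; then PPh3 (excess), MeCN, rt
Reagents that add atoms: carbon tetrabromide (BrC(Br)(Br)Br); triphenylphosphine (c1ccc(cc1)P(c1ccccc1)c1ccccc1)
Why: Appel bromination of the primary allylic alcohol followed by SN2 quaternisation of triphenylphosphine gives the C11 phosphonium salt under neutral conditions that spare the silyl ethers and the β,γ-unsaturated ketone.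

Step 22
Reactants: 38 [(2E)-3-({[tert-butyl(dimethyl)silyl]oxy}methyl)-5-[(4R)-4-{[tert-butyl(dimethyl)silyl]oxy}-2,6,6-trimethylcyclohex-1-en-1-yl]-4-oxopent-2-en-1-yl](triphenyl)phosphonium bromide; 22 (2E,4E,6E,8E,10E,12E)-13-[(1R,4R)-4-hydroxy-2,6,6-trimethylcyclohex-2-en-1-yl]-2,7,11-trimethyltrideca-2,4,6,8,10,12-hexaenal
Product: 40 (3R,3'R,6'R)-3,19-bis{[tert-butyl(dimethyl)silyl]oxy}-3'-hydroxy-7,8-dihydro-β,ε-caroten-8-one, via ylide 39 (not isolated)
Conditions: 1,2-epoxybutane/EtOH, 70 °C, dark, Ar; then I2 (cat.), CH2Cl2, rt, diffuse light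
Reagents that add atoms: none
Why: Wittig olefination under base-free epoxide conditions (bromide opens the epoxide and the alkoxide deprotonates the salt) should join the keto-stabilised vinylogous ylide to the polyenal at C11=C12 without enolising the C8 ketone, and iodine equilibration should give the all-E chain.

Step 23
Reactants: 40 (3R,3'R,6'R)-3,19-bis{[tert-butyl(dimethyl)silyl]oxy}-3'-hydroxy-7,8-dihydro-β,ε-caroten-8-one
Product: 41 (3R,3'R,6'R)-3,3',19-trihydroxy-7,8-dihydro-β,ε-caroten-8-one (siphonaxanthin)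
Conditions: HF·pyridine, pyridine, THF, 0 °C → rt
Reagents that add atoms: none
Why: Buffered fluoride desilylation should remove both silyl ethers and leave the polyene, the β,γ-unsaturated ketone and the allylic carbinols untouched.

**Compound list**
1 | 3,3-dimethylglutaric anhydride (4,4-dimethyloxane-2,6-dione) | CC1(C)CC(=O)OC(=O)C1 | starting material
2 | 5-methoxy-3,3-dimethyl-5-oxopentanoic acid | COC(=O)CC(C)(C)CC(=O)O | intermediate
3 | propyne | CC#C | starting material
4 | methyl 5-chloro-3,3-dimethyl-5-oxopentanoate (acid chloride) | COC(=O)CC(C)(C)CC(=O)Cl | intermediate (not isolated)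
5 | methyl 3,3-dimethyl-5-oxooct-6-ynoate | CC#CC(=O)CC(C)(C)CC(=O)OC | intermediate
6 | methyl (6Z)-7-iodo-3,3-dimethyl-5-oxooct-6-enoate | C/C(I)=C/C(=O)CC(C)(C)CC(=O)OC | intermediate
7 | methyl (5S,6Z)-5-hydroxy-7-iodo-3,3-dimethyloct-6-enoate (hydroxy ester) | C/C(I)=C/[C@@H](O)CC(C)(C)CC(=O)OC | intermediate (not isolated)
8 | (6S)-6-[(1Z)-2-iodoprop-1-en-1-yl]-4,4-dimethyloxan-2-one | C/C(I)=C/[C@@H]1CC(C)(C)CC(=O)O1 | intermediate
9 | lithium (6S)-6-[(1Z)-2-iodoprop-1-en-1-yl]-4,4-dimethyl-5,6-dihydro-4H-pyran-2-olate (lithium enolate) | C/C(I)=C/[C@@H]1CC(C)(C)C=C(O[Li])O1 | intermediate (not isolated)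
10 | chlorozinc (6S)-6-[(1Z)-2-iodoprop-1-en-1-yl]-4,4-dimethyl-5,6-dihydro-4H-pyran-2-olate (chlorozinc enolate) | C/C(I)=C/[C@@H]1CC(C)(C)C=C(O[Zn]Cl)O1 | intermediate (not isolated)
11 | (1S,4R)-5,8,8-trimethyl-2-oxabicyclo[2.2.2]oct-5-en-3-one | CC1=C[C@@H]2CC(C)(C)[C@H]1C(=O)O2 | intermediate
12 | (1S,4R)-5,8,8-trimethyl-2-oxabicyclo[2.2.2]oct-5-en-3-ol (both anomers) | CC1=C[C@@H]2CC(C)(C)[C@H]1C(O)O2 | intermediate
13 | 1-(triphenyl-λ5-phosphanylidene)propan-2-one | CC(=O)C=P(c1ccccc1)(c1ccccc1)c1ccccc1 | starting material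
14 | (3E)-4-[(1R,4S)-4-hydroxy-2,6,6-trimethylcyclohex-2-en-1-yl]but-3-en-2-one (3,6-cis-3-hydroxy-α-ionone) | CC1=C[C@@H](O)CC(C)(C)[C@H]1/C=C/C(C)=O | intermediate
15 | (1R,4R)-3,5,5-trimethyl-4-[(1E)-3-oxobut-1-en-1-yl]cyclohex-2-en-1-yl 4-nitrobenzoate | CC1=C[C@H](OC(=O)c2ccc(cc2)[N+](=O)[O-])CC(C)(C)[C@H]1/C=C/C(C)=O | intermediate
16 | (3E)-4-[(1R,4R)-4-hydroxy-2,6,6-trimethylcyclohex-2-en-1-yl]but-3-en-2-one ((3R,6R)-3-hydroxy-α-ionone) | CC1=C[C@H](O)CC(C)(C)[C@H]1/C=C/C(C)=O | intermediate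
17 | vinylmagnesium bromide | C=C[Mg]Br | starting material
18 | (1E)-1-[(1R,4R)-4-hydroxy-2,6,6-trimethylcyclohex-2-en-1-yl]-3-methylpenta-1,4-dien-3-ol (both C3 epimers) | CC1=C[C@H](O)CC(C)(C)[C@H]1/C=C/C(C)(O)C=C | intermediate
19 | [(2E,4E)-5-[(1R,4R)-4-hydroxy-2,6,6-trimethylcyclohex-2-en-1-yl]-3-methylpenta-2,4-dien-1-yl](triphenyl)phosphonium bromide | CC1=C[C@H](O)CC(C)(C)[C@H]1/C=C/C(C)=C/C[P+](c1ccccc1)(c1ccccc1)c1ccccc1.[Br-] | intermediate
20 | (2E,4E,6E)-2,7-dimethylocta-2,4,6-trienedial | O=C/C(C)=C/C=C/C=C(C)/C=O | starting material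
21 | [(2E,4E)-5-[(1R,4R)-4-hydroxy-2,6,6-trimethylcyclohex-2-en-1-yl]-3-methylpenta-2,4-dien-1-ylidene](triphenyl)-λ5-phosphane (ylide) | CC1=C[C@H](O)CC(C)(C)[C@H]1/C=C/C(C)=C/C=P(c1ccccc1)(c1ccccc1)c1ccccc1 | intermediate (not isolated)
22 | (2E,4E,6E,8E,10E,12E)-13-[(1R,4R)-4-hydroxy-2,6,6-trimethylcyclohex-2-en-1-yl]-2,7,11-trimethyltrideca-2,4,6,8,10,12-hexaenal | CC1=C[C@H](O)CC(C)(C)[C@H]1/C=C/C(C)=C/C=C/C(C)=C/C=C/C=C(C)/C=O | intermediate
23 | (4R,6R)-4-hydroxy-2,2,6-trimethylcyclohexan-1-one | C[C@@H]1C[C@@H](O)CC(C)(C)C1=O | starting material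
24 | (4R,6R)-4-{[tert-butyl(dimethyl)silyl]oxy}-2,2,6-trimethylcyclohexan-1-one | C[C@@H]1C[C@@H](O[Si](C)(C)C(C)(C)C)CC(C)(C)C1=O | intermediate
25 | lithium (4R)-4-{[tert-butyl(dimethyl)silyl]oxy}-2,6,6-trimethylcyclohex-1-en-1-olate (lithium enolate) | [Li]OC1=C(C)C[C@@H](O[Si](C)(C)C(C)(C)C)CC1(C)C | intermediate (not isolated)
26 | (4R)-4-{[tert-butyl(dimethyl)silyl]oxy}-2,6,6-trimethylcyclohex-1-en-1-yl trifluoromethanesulfonate | FC(F)(F)S(=O)(=O)OC1=C(C)C[C@@H](O[Si](C)(C)C(C)(C)C)CC1(C)C | intermediate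
27 | 2-bromo-N-methoxy-N-methylacetamide | CON(C)C(=O)CBr | starting material
28 | bromo{2-[methoxy(methyl)amino]-2-oxoethyl}zinc (zinc reagent) | CON(C)C(=O)C[Zn]Br | intermediate (not isolated)
29 | 2-[(4R)-4-{[tert-butyl(dimethyl)silyl]oxy}-2,6,6-trimethylcyclohex-1-en-1-yl]-N-methoxy-N-methylacetamide | CON(C)C(=O)CC1=C(C)C[C@@H](O[Si](C)(C)C(C)(C)C)CC1(C)C | intermediate
30 | but-2-yne-1,4-diol | OCC#CCO | starting material
31 | (2E)-2-(tributylstannyl)but-2-ene-1,4-diol | OC/C=C(\CO)[Sn](CCCC)(CCCC)CCCC | intermediate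
32 | (2E)-2-(tributylstannyl)-4-[(triethylsilyl)oxy]but-2-en-1-ol | CC[Si](CC)(CC)OC/C=C(\CO)[Sn](CCCC)(CCCC)CCCC | intermediate
33 | tert-butyl(dimethyl){[(2E)-2-(tributylstannyl)-4-[(triethylsilyl)oxy]but-2-en-1-yl]oxy}silane | CC[Si](CC)(CC)OC/C=C(\CO[Si](C)(C)C(C)(C)C)[Sn](CCCC)(CCCC)CCCC | intermediate
34 | {(2Z)-1-{[tert-butyl(dimethyl)silyl]oxy}-4-[(triethylsilyl)oxy]but-2-en-2-yl}lithium (vinyllithium) | CC[Si](CC)(CC)OC/C=C(\CO[Si](C)(C)C(C)(C)C)[Li] | intermediate (not isolated)
35 | (3E)-3-({[tert-butyl(dimethyl)silyl]oxy}methyl)-1-[(4R)-4-{[tert-butyl(dimethyl)silyl]oxy}-2,6,6-trimethylcyclohex-1-en-1-yl]-5-[(triethylsilyl)oxy]pent-3-en-2-one | CC[Si](CC)(CC)OC/C=C(\CO[Si](C)(C)C(C)(C)C)C(=O)CC1=C(C)C[C@@H](O[Si](C)(C)C(C)(C)C)CC1(C)C | intermediate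
36 | (3E)-3-({[tert-butyl(dimethyl)silyl]oxy}methyl)-1-[(4R)-4-{[tert-butyl(dimethyl)silyl]oxy}-2,6,6-trimethylcyclohex-1-en-1-yl]-5-hydroxypent-3-en-2-one | OC/C=C(\CO[Si](C)(C)C(C)(C)C)C(=O)CC1=C(C)C[C@@H](O[Si](C)(C)C(C)(C)C)CC1(C)C | intermediate
37 | (3E)-5-bromo-3-({[tert-butyl(dimethyl)silyl]oxy}methyl)-1-[(4R)-4-{[tert-butyl(dimethyl)silyl]oxy}-2,6,6-trimethylcyclohex-1-en-1-yl]pent-3-en-2-one (allylic bromide) | BrC/C=C(\CO[Si](C)(C)C(C)(C)C)C(=O)CC1=C(C)C[C@@H](O[Si](C)(C)C(C)(C)C)CC1(C)C | intermediate (not isolated)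
38 | [(2E)-3-({[tert-butyl(dimethyl)silyl]oxy}methyl)-5-[(4R)-4-{[tert-butyl(dimethyl)silyl]oxy}-2,6,6-trimethylcyclohex-1-en-1-yl]-4-oxopent-2-en-1-yl](triphenyl)phosphonium bromide | [Br-].c1ccccc1[P+](c1ccccc1)(c1ccccc1)C/C=C(\CO[Si](C)(C)C(C)(C)C)C(=O)CC1=C(C)C[C@@H](O[Si](C)(C)C(C)(C)C)CC1(C)C | intermediate
39 | [(2E)-3-({[tert-butyl(dimethyl)silyl]oxy}methyl)-5-[(4R)-4-{[tert-butyl(dimethyl)silyl]oxy}-2,6,6-trimethylcyclohex-1-en-1-yl]-4-oxopent-2-en-1-ylidene](triphenyl)-λ5-phosphane (ylide) | c1ccccc1P(c1ccccc1)(c1ccccc1)=C/C=C(\CO[Si](C)(C)C(C)(C)C)C(=O)CC1=C(C)C[C@@H](O[Si](C)(C)C(C)(C)C)CC1(C)C | intermediate (not isolated)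
40 | (3R,3'R,6'R)-3,19-bis{[tert-butyl(dimethyl)silyl]oxy}-3'-hydroxy-7,8-dihydro-β,ε-caroten-8-one | CC1=C[C@H](O)CC(C)(C)[C@H]1/C=C/C(C)=C/C=C/C(C)=C/C=C/C=C(C)/C=C/C=C(\CO[Si](C)(C)C(C)(C)C)C(=O)CC1=C(C)C[C@@H](O[Si](C)(C)C(C)(C)C)CC1(C)C | intermediate
41 | (3R,3'R,6'R)-3,3',19-trihydroxy-7,8-dihydro-β,ε-caroten-8-one (siphonaxanthin) | CC1=C[C@H](O)CC(C)(C)[C@H]1/C=C/C(C)=C/C=C/C(C)=C/C=C/C=C(C)/C=C/C=C(\CO)C(=O)CC1=C(C)C[C@@H](O)CC1(C)C | target

**Step count and risks**

Total step count: 23. Longest linear sequence: 14 steps (steps 1 to 12, then 22 and 23).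

Steps most likely to fail:

Step 5. The ring closure may lose out to intermolecular Claisen condensation of the lactone enolate, to [3,3] ring contraction of the allylic lactone enolate, or to ionisation of the allylic C–O bond by zerovalent palladium followed by loss of CO2. The boat geometry needed for reductive elimination may also be reached too slowly, so that the alkenylpalladium intermediate is simply protonated. The fallback gives up the bridging and sets out from hydroxy ester 7, isolated after the reduction of step 4 instead of being lactonised. Silylation (t-BuMe2SiCl, imidazole) gives methyl (5S,6Z)-5-{[tert-butyl(dimethyl)silyl]oxy}-7-iodo-3,3-dimethyloct-6-enoate F1. LiN(SiMe3)2 (2.2 equiv) turns it into its lithium ester enolate F2, which closes the unstrained cyclohexene by Pd-catalysed α-alkenylation of an open-chain ester enolate (Pd2(dba)3, P(t-Bu)3, THF, rt). After α-protonation of the product dienolate this gives methyl (4S)-4-{[tert-butyl(dimethyl)silyl]oxy}-2,6,6-trimethylcyclohex-2-ene-1-carboxylate F3 as both C1 epimers. Bu4NF/AcOH frees methyl (4S)-4-hydroxy-2,6,6-trimethylcyclohex-2-ene-1-carboxylate F4. DBU in toluene at 80 °C, with removal of methanol, equilibrates C1 and drains the cis epimer by lactonisation, so that the route is rejoined at lactone 11.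

Step 15. Oxidative addition and transmetalation at the tetrasubstituted triflate, which is flanked by a quaternary carbon, may be too slow, so that the zinc enolate is protonated or the triflate is reduced. The fallback sets out from triflate 26 and bypasses amide 29. Stille coupling with allyltributylstannane (Pd(PPh3)4, LiCl, THF, reflux) gives tert-butyl(dimethyl){[(1R)-3,5,5-trimethyl-4-(prop-2-en-1-yl)cyclohex-3-en-1-yl]oxy}silane F5. Lemieux–Johnson cleavage of its monosubstituted double bond (OsO4 cat., NaIO4, 2,6-lutidine, dioxane/H2O) gives 2-[(4R)-4-{[tert-butyl(dimethyl)silyl]oxy}-2,6,6-trimethylcyclohex-1-en-1-yl]acetaldehyde F6. Addition of vinyllithium 34 at −78 °C gives (3E)-3-({[tert-butyl(dimethyl)silyl]oxy}methyl)-1-[(4R)-4-{[tert-butyl(dimethyl)silyl]oxy}-2,6,6-trimethylcyclohex-1-en-1-yl]-5-[(triethylsilyl)oxy]pent-3-en-2-ol F7, and Dess–Martin oxidation of this allylic alcohol rejoins the route at enone 35.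

Step 22. The delocalised keto-stabilised ylide may lose the C9=C10 geometry, may eliminate the C19 silyloxy group from its enolate form, or may react too slowly with the polyenal. The fallback reverses the polarity of the coupling and sets out from alcohol 36 and aldehyde 22. MnO2 oxidation of 36 gives (2E)-3-({[tert-butyl(dimethyl)silyl]oxy}methyl)-5-[(4R)-4-{[tert-butyl(dimethyl)silyl]oxy}-2,6,6-trimethylcyclohex-1-en-1-yl]-4-oxopent-2-enal F8. NaBH4 reduction of 22 gives (2E,4E,6E,8E,10E,12E)-13-[(1R,4R)-4-hydroxy-2,6,6-trimethylcyclohex-2-en-1-yl]-2,7,11-trimethyltrideca-2,4,6,8,10,12-hexaen-1-ol F9, and PPh3·HBr in MeOH turns this into [(2E,4E,6E,8E,10E,12E)-13-[(1R,4R)-4-hydroxy-2,6,6-trimethylcyclohex-2-en-1-yl]-2,7,11-trimethyltrideca-2,4,6,8,10,12-hexaen-1-yl](triphenyl)phosphonium bromide F10. NaOMe generates its more reactive polyenyl ylide F11, which should condense with the aldehyde group of F8 in a Wittig reaction and, after iodine equilibration, rejoin the route at 40.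

**Further compounds**
F1 | step 5 | methyl (5S,6Z)-5-{[tert-butyl(dimethyl)silyl]oxy}-7-iodo-3,3-dimethyloct-6-enoate | C/C(I)=C/[C@@H](O[Si](C)(C)C(C)(C)C)CC(C)(C)CC(=O)OC
F2 | step 5 | lithium ester enolate of F1 | C/C(I)=C/[C@@H](O[Si](C)(C)C(C)(C)C)CC(C)(C)C=C(O[Li])OC
F3 | step 5 | methyl (4S)-4-{[tert-butyl(dimethyl)silyl]oxy}-2,6,6-trimethylcyclohex-2-ene-1-carboxylate (both C1 epimers) | CC1=C[C@@H](O[Si](C)(C)C(C)(C)C)CC(C)(C)C1C(=O)OC
F4 | step 5 | methyl (4S)-4-hydroxy-2,6,6-trimethylcyclohex-2-ene-1-carboxylate (both C1 epimers) | CC1=C[C@@H](O)CC(C)(C)C1C(=O)OC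
F5 | step 15 | tert-butyl(dimethyl){[(1R)-3,5,5-trimethyl-4-(prop-2-en-1-yl)cyclohex-3-en-1-yl]oxy}silane | C=CCC1=C(C)C[C@@H](O[Si](C)(C)C(C)(C)C)CC1(C)C
F6 | step 15 | 2-[(4R)-4-{[tert-butyl(dimethyl)silyl]oxy}-2,6,6-trimethylcyclohex-1-en-1-yl]acetaldehyde | O=CCC1=C(C)C[C@@H](O[Si](C)(C)C(C)(C)C)CC1(C)C
F7 | step 15 | (3E)-3-({[tert-butyl(dimethyl)silyl]oxy}methyl)-1-[(4R)-4-{[tert-butyl(dimethyl)silyl]oxy}-2,6,6-trimethylcyclohex-1-en-1-yl]-5-[(triethylsilyl)oxy]pent-3-en-2-ol (both C2 epimers) | CC[Si](CC)(CC)OC/C=C(\CO[Si](C)(C)C(C)(C)C)C(O)CC1=C(C)C[C@@H](O[Si](C)(C)C(C)(C)C)CC1(C)C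
F8 | step 22 | (2E)-3-({[tert-butyl(dimethyl)silyl]oxy}methyl)-5-[(4R)-4-{[tert-butyl(dimethyl)silyl]oxy}-2,6,6-trimethylcyclohex-1-en-1-yl]-4-oxopent-2-enal | O=C/C=C(\CO[Si](C)(C)C(C)(C)C)C(=O)CC1=C(C)C[C@@H](O[Si](C)(C)C(C)(C)C)CC1(C)C
F9 | step 22 | (2E,4E,6E,8E,10E,12E)-13-[(1R,4R)-4-hydroxy-2,6,6-trimethylcyclohex-2-en-1-yl]-2,7,11-trimethyltrideca-2,4,6,8,10,12-hexaen-1-ol | CC1=C[C@H](O)CC(C)(C)[C@H]1/C=C/C(C)=C/C=C/C(C)=C/C=C/C=C(C)/CO
F10 | step 22 | [(2E,4E,6E,8E,10E,12E)-13-[(1R,4R)-4-hydroxy-2,6,6-trimethylcyclohex-2-en-1-yl]-2,7,11-trimethyltrideca-2,4,6,8,10,12-hexaen-1-yl](triphenyl)phosphonium bromide | CC1=C[C@H](O)CC(C)(C)[C@H]1/C=C/C(C)=C/C=C/C(C)=C/C=C/C=C(C)/C[P+](c1ccccc1)(c1ccccc1)c1ccccc1.[Br-]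
F11 | step 22 | ylide of F10 | CC1=C[C@H](O)CC(C)(C)[C@H]1/C=C/C(C)=C/C=C/C(C)=C/C=C/C=C(C)/C=P(c1ccccc1)(c1ccccc1)c1ccccc1
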